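1.87 mM is the number to hold on to: the chain budget, the pre-initiator charged minus the impurity charged, on the reading that each impurity takes one initiator before any chain can begin.

| flask | free monomer | transfer agent | pre-initiator | impurity | remark | time |
|---|---|---|---|---|---|---|
| alpha | 0.050 M | 0.015 M | 2.5 mM | 0.63 mM | the very flask that is asked about, followed so far |  |
| gamma | 0.050 M | 0.030 M | 2.5 mM | 0.63 mM | run made earlier |  |
| flask | 0.050 M | 0.0150 M | 2.5 mM | 0.63 mM |  | 12 min |

| run | time / min | monomer in chains / % | free monomer / % |
|---|---|---|---|
| alpha | 0.500 | 0.7 | 100.8 |
| alpha | 0.667 | 0 | 99.4 |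
| alpha | 1.00 | 0.3 | 101.5 |
| alpha | 1.50 | 1.3 | 97.8 |
| alpha | 2.50 | 1.9 | 97.7 |
| alpha | 4.00 | 2.4 | 97.7 |
| alpha | 6.00 | 10.9 | 90.7 |
| gamma | 1.33 | 0 | 100.2 |
| gamma | 2.50 | 1.8 | 99.8 |
| gamma | 4.00 | 4.0 | 95.9 |
| gamma | 5.00 | 6.0 | 93.3 |
| gamma | 6.00 | 11.6 | 88.7 |
| gamma | 8.00 | 19.3 | 81.3 |

(readings scatter by 1 percentage point)

- the average divides the monomer in chains by the number of chains begun, living and dead together
- steps under discussion: free monomer + initiator -> living end + monomer in chains; free monomer + living end -> monomer in chains + living end; living end + transfer agent -> dead chain; free monomer -> decomposition product; initiator + impurity -> spent initiator; pre-initiator -> initiator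
- the earlier runs do not show the number of chains; that part of a forecast is a guess

- average number of monomer units in a chain (chains begun, living or dead) at 12 min
- part of the free monomer that has reacted at 12 min

Build the flask one process at a time, and calibrate on the gamma run, which was followed longer than the alpha run. Take growth first, pseudo-first-order in free monomer, so that the logarithm of the monomer's fall follows the time integral of [living end]:

ln(charged / left) = 0.207 at 8.00 min

With [living end] constant that scales with time and gives 26.7 % reacted at 12 min.

Now let first-order release feed the living ends. The gamma run reads 0 % at 1.33 min but 1.8 % at 2.50 min. I take that as the moment when release has just covered the impurity, which gives: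

k = ln([pre-initiator] / budget) / lag = 0.116 min⁻¹

Release alone, with no impurity subtracted, bends the integral upward and gives 33.6 %.

Then subtract the impurity, so that [living end] starts from nothing at the lag:

∫[living end]dt = budget × (t − lag) − (budget − [pre-initiator] e^(−kt)) / k

That gives 41.7 %.

The rest adds nothing I can read: at 6.00 min the free monomer stands at 90.7 % in alpha and 88.7 % in gamma, despite twice the transfer agent in gamma, and at 8.00 min gamma's two columns sum to 101 %.

Chains begun by 12 min come to 1.25 mM, so I commit to an average of 16.7.

The forecast said 40 % and 20 units, adding “This is a guess, since chain number was unobserved”.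

The flask gives 38.8 % and 14.8 units.

    free monomer + initiator → living end + monomer in chains (k = 24.0 L mol⁻¹ min⁻¹)
    free monomer + living end → monomer in chains + living end, rate k2*[living end]*[free monomer] (k = 62.0 L mol⁻¹ min⁻¹)
    living end + transfer agent → dead chain (kL = 0.510 L mol⁻¹ min⁻¹)
    free monomer → decomposition product (k = 6.70 × 10⁻⁵ min⁻¹)
    initiator + impurity → spent initiator (k = 13000 L mol⁻¹ min⁻¹)
    pre-initiator → initiator (k = 0.140 min⁻¹)

At 12 min this flask is far from rest, with 61 % of its free monomer and 19 % of its pre-initiator left. By 120 min free monomer is down to 0.0169 %, and living ends, dead chains and remaining initiator total 1.87 mM against the budget of 1.87 mM. The average climbs to 27.1, with charge over budget at 26.7. A neighbour flask, with 1.6 × 10⁻⁴ M of impurity, has its budget raised by 0.470 mM and holds 0.443 mM more living and dead chains at 12 min. In this flask, living ends fall from 0.00125 M to 8.24 × 10⁻⁴ M by 120 min, while dead chains reach 0.00102 M.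

Readings and results were generated by integration with made-up constants; scatter was added.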